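**Plan**
- Retrosynthesis: the two protecting groups and the O–CH3 bond are removed first. Then the C2–CH2 bond and the C3–O bond of the hetero ring are cut together, which leads back to a 4-(benzyloxy)-2,3-didehydroquinoline, an alkyl Grignard reagent and an oxygen electrophile. The chain is cut at its two C–CH3 bonds back to a bromo ester.
- Enabling feature: the only two substituents of the pyridone ring sit on neighbouring carbons, C2 (alkyl) and C3 (oxygen), flanked by N1 and by the C4 oxygen. They map onto the two ends of a C2≡C3 triple bond that both neighbours polarise in the same sense.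
- Forward: the quinoline bicycle is bought intact, so no ring is built. The chain arm comes from methyl 11-bromoundecanoate (MeMgBr, silylation, Mg). It is joined at C2 in the hetaryne step, which also places oxygen on C3. O-Methylation and a one-pot debenzylation/desilylation then give the 4(1H)-quinolone.
- Stereochemistry: none to set, the target has no stereocentre.

Key step: step 5

Remark: the 4-hydroxyquinoline set free in the last step is taken to rest as the 4(1H)-quinolone tautomer drawn for the target.

**Route**

Step 1
Reactants: 1 methyl 11-bromoundecanoate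
Product: 2 12-bromo-2-methyldodecan-2-ol
Conditions: MeMgBr (2.3 equiv), THF, −20 → 0 °C; aq NH4Cl
Reagents that add atoms: methylmagnesium bromide C[Mg]Br
Why: Double Grignard addition to the ester gives the tertiary carbinol, and the primary C–Br bond should be inert to MeMgBr at this temperature without a coupling catalyst.

Step 2
Reactants: 2 12-bromo-2-methyldodecan-2-ol
Product: 3 [(12-bromo-2-methyldodecan-2-yl)oxy]triethylsilane
Conditions: TESOTf, 2,6-lutidine, CH2Cl2, 0 °C
Reagents that add atoms: triethylsilyl trifluoromethanesulfonate CC[Si](CC)(CC)OS(=O)(=O)C(F)(F)F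
Why: Silyl triflate silylation is the standard way to cap a hindered tertiary alcohol, and the TES ether should survive organomagnesium chemistry and alkaline peroxide.

Step 3
Reactants: 3 [(12-bromo-2-methyldodecan-2-yl)oxy]triethylsilane
Product: 4 [11-methyl-11-(triethylsilyloxy)dodecyl]magnesium bromide (LiCl-complexed THF solution, titrated and used directly)
Conditions: Mg turnings (DIBAL-H activated), LiCl, THF, 25–40 °C
Reagents that add atoms: magnesium [Mg]
Why: LiCl-assisted oxidative insertion of magnesium into a primary alkyl bromide (Grignard formation) tolerates the remote silyl ether, and slow addition should keep Wurtz coupling low.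

Step 4
Reactants: 5 3-bromo-4-chloroquinoline
Product: 6 4-(benzyloxy)-3-bromoquinoline
Conditions: BnOH, NaH, THF, 0 °C → reflux
Reagents that add atoms: benzyl alcohol OCc1ccccc1
Why: Nucleophilic aromatic substitution by benzyloxide should take place only at C4, the position activated by the ring nitrogen, while the C3–Br bond is not activated and stays.

Step 5
Reactants: 6 4-(benzyloxy)-3-bromoquinoline; 4 [11-methyl-11-(triethylsilyloxy)dodecyl]magnesium bromide
Product: 11 4-(benzyloxy)-2-[11-methyl-11-(triethylsilyloxy)dodecyl]quinolin-3-ol, via 2-quinolylmagnesium chloride 7 (not isolated), via 2,3-quinolyne 8 (not isolated), via 3-quinolylmagnesium bromide 9 (not isolated), via dimethyl 3-quinolylboronate 10 (not isolated)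
Conditions: TMPMgCl·LiCl (1.1 equiv), THF, −20 °C; then 4 (2.5 equiv), −20 → 65 °C (sealed); then B(OMe)3, −20 °C → rt; then 30% H2O2, aq NaOH, 0 °C → rt
Reagents that add atoms: hydrogen peroxide OO
Why: Proposed new method: TMPMgCl·LiCl removes the C2–H flanked by N1 and C3–Br (a known directed magnesiation of 3-haloquinolines), and on warming 7 should lose MgBrCl across C2–C3 to give hetaryne 8, to which the alkyl–Mg bond of 4 adds with carbon going to C2 and magnesium to C3; the aryl–Mg bond of 9 is then converted through borate 10 into the C3–OH group by the usual 1,2-shift of the aryl group from boron to oxygen. The closest known reaction types are the regioselective carbomagnesiation of alkoxy-substituted 3,4-pyridynes with Grignard reagents followed by electrophilic trapping of the pyridylmagnesium, and the amination of 3-bromo-4-alkoxypyridines at C2 through 2,3-pyridynes; what is new is a 2,3-quinolyne taking up an sp3 Grignard reagent and an oxygen electrophile in one operation. No ring is closed and no stereocentre is formed. The step needs regioselective addition to the C2≡C3 bond: attack at C2 leaves the in-plane carbanion at C3, away from the N1 lone pair and beside the inductively withdrawing, magnesium-chelating C4–OBn group, whereas attack at C3 would place it at C2 next to the nitrogen lone pair, so both flanking groups direct the alkyl group to C2. Chemoselectivity should rest on complete metalation of C2 before 4 is added, which blocks 1,2-addition of 4 to the C2=N bond, and on the excess of 4 over the hindered arylmagnesium 9, which should suppress oligomerisation of 8.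

Step 6
Reactants: 11 4-(benzyloxy)-2-[11-methyl-11-(triethylsilyloxy)dodecyl]quinolin-3-ol
Product: 12 4-(benzyloxy)-3-methoxy-2-[11-methyl-11-(triethylsilyloxy)dodecyl]quinoline
Conditions: MeI (1.2 equiv), K2CO3, DMF, 0 °C → rt
Reagents that add atoms: iodomethane CI
Why: Williamson O-methylation of the 3-quinolinolate should win over N-methylation because the ring nitrogen is shielded by the 2-alkyl chain and the peri C8–H.

Step 7
Reactants: 12 4-(benzyloxy)-3-methoxy-2-[11-methyl-11-(triethylsilyloxy)dodecyl]quinoline
Product: 13 2-(11-hydroxy-11-methyldodecyl)-3-methoxyquinolin-4(1H)-one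
Conditions: H2 (1 atm), 10% Pd/C, MeOH, HCl (0.05 M), rt; aq NaHCO3
Reagents that add atoms: none
Why: Hydrogenolysis of the benzylic C–O bond frees the 4-hydroxyquinoline, which tautomerises to the 4(1H)-quinolone, while the dilute methanolic acid solvolyses the TES ether in the same pot and should leave the aryl methyl ether and the tertiary alcohol untouched.

**Compound list**

1 | methyl 11-bromoundecanoate | COC(=O)CCCCCCCCCCBr | starting material
2 | 12-bromo-2-methyldodecan-2-ol | CC(C)(O)CCCCCCCCCCBr | intermediate
3 | [(12-bromo-2-methyldodecan-2-yl)oxy]triethylsilane | CC[Si](CC)(CC)OC(C)(C)CCCCCCCCCCBr | intermediate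
4 | [11-methyl-11-(triethylsilyloxy)dodecyl]magnesium bromide | CC[Si](CC)(CC)OC(C)(C)CCCCCCCCCC[Mg]Br | intermediate
5 | 3-bromo-4-chloroquinoline | Clc1c(Br)cnc2ccccc12 | starting material
6 | 4-(benzyloxy)-3-bromoquinoline | Brc1cnc2ccccc2c1OCc1ccccc1 | intermediate
7 | [4-(benzyloxy)-3-bromoquinolin-2-yl]magnesium chloride | Cl[Mg]c1nc2ccccc2c(OCc2ccccc2)c1Br | intermediate
8 | 4-(benzyloxy)-2,3-didehydroquinoline | C(c1ccccc1)OC1=C2C=CC=CC2=NC#C1 | intermediate
9 | {4-(benzyloxy)-2-[11-methyl-11-(triethylsilyloxy)dodecyl]quinolin-3-yl}magnesium bromide | CC[Si](CC)(CC)OC(C)(C)CCCCCCCCCCc1nc2ccccc2c(OCc2ccccc2)c1[Mg]Br | intermediate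
10 | dimethyl {4-(benzyloxy)-2-[11-methyl-11-(triethylsilyloxy)dodecyl]quinolin-3-yl}boronate | CC[Si](CC)(CC)OC(C)(C)CCCCCCCCCCc1nc2ccccc2c(OCc2ccccc2)c1B(OC)OC | intermediate
11 | 4-(benzyloxy)-2-[11-methyl-11-(triethylsilyloxy)dodecyl]quinolin-3-ol | CC[Si](CC)(CC)OC(C)(C)CCCCCCCCCCc1nc2ccccc2c(OCc2ccccc2)c1O | intermediate
12 | 4-(benzyloxy)-3-methoxy-2-[11-methyl-11-(triethylsilyloxy)dodecyl]quinoline | CC[Si](CC)(CC)OC(C)(C)CCCCCCCCCCc1nc2ccccc2c(OCc2ccccc2)c1OC | intermediate
13 | 2-(11-hydroxy-11-methyldodecyl)-3-methoxyquinolin-4(1H)-one | COc1c(CCCCCCCCCCC(C)(C)O)[nH]c2ccccc2c1=O | target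

**Summary**

Total step count: 7. Longest linear sequence: 6 steps (steps 1, 2, 3, 5, 6, 7).

Steps most likely to fail:

1. Step 5. The hetaryne may be lost to oligomerisation or to addition of the liberated amine, the elimination may set in only at a temperature at which the organomagnesium species degrade, or the alkyl group may add with the wrong orientation. The fallback uses known chemistry, sets out from 6 and 4 and comes back at 11. Compound 6 is magnesiated at C2 as before (to 7) and quenched with iodine to give 4-(benzyloxy)-3-bromo-2-iodoquinoline F1. Grignard reagent 4 is transmetalated with ZnCl2 to [11-methyl-11-(triethylsilyloxy)dodecyl]zinc chloride F2. A Negishi coupling (Pd(dppf)Cl2, THF, 50 °C) should join F2 selectively to the C2–I bond, the weaker carbon–halogen bond and the one next to nitrogen, to give 4-(benzyloxy)-3-bromo-2-[11-methyl-11-(triethylsilyloxy)dodecyl]quinoline F3. Bromine–magnesium exchange with i-PrMgCl·LiCl then gives {4-(benzyloxy)-2-[11-methyl-11-(triethylsilyloxy)dodecyl]quinolin-3-yl}magnesium chloride F4, which is borylated with B(OMe)3 to 10 and oxidised with H2O2/NaOH to 11.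

2. Step 6. Methylation may occur at the ring nitrogen (quaternisation) in competition with the phenolic oxygen. The fallback makes the C3–OMe bond at carbon, so that no free 3-hydroxyquinoline meets a methylating agent; it sets out from 6 and 4 and comes back at 12. The arylmagnesium 9, generated as in step 5, is quenched with 2-isopropoxy-4,4,5,5-tetramethyl-1,3,2-dioxaborolane in place of trimethyl borate to give 4-(benzyloxy)-2-[11-methyl-11-(triethylsilyloxy)dodecyl]-3-(4,4,5,5-tetramethyl-1,3,2-dioxaborolan-2-yl)quinoline F5, which is isolated. A Chan–Evans–Lam etherification of F5 with methanol (Cu(OAc)2, DMAP, 4 Å MS, O2, MeOH/CH2Cl2) should then give 12 directly.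

3. Step 7. The hydrogenolysis may stall through catalyst poisoning by the basic nitrogen, the hetero ring may be over-reduced, or the acid may ionise the tertiary alcohol. The fallback is non-reductive and non-acidic, sets out from 12 and comes back at 13. TBAF in THF removes the silyl group to give 12-[4-(benzyloxy)-3-methoxyquinolin-2-yl]-2-methyldodecan-2-ol F6. Sodium ethanethiolate in DMF at 80 °C should then cleave the benzyl ether by SN2 attack at the benzylic carbon, with the 4-quinolinolate as leaving group and the less reactive 3-methyl ether left intact, and protonation on work-up gives 13.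

**Further compounds**

F1 | step 5 | 4-(benzyloxy)-3-bromo-2-iodoquinoline | Ic1nc2ccccc2c(OCc2ccccc2)c1Br
F2 | step 5 | [11-methyl-11-(triethylsilyloxy)dodecyl]zinc chloride | CC[Si](CC)(CC)OC(C)(C)CCCCCCCCCC[Zn]Cl
F3 | step 5 | 4-(benzyloxy)-3-bromo-2-[11-methyl-11-(triethylsilyloxy)dodecyl]quinoline | CC[Si](CC)(CC)OC(C)(C)CCCCCCCCCCc1nc2ccccc2c(OCc2ccccc2)c1Br
F4 | step 5 | {4-(benzyloxy)-2-[11-methyl-11-(triethylsilyloxy)dodecyl]quinolin-3-yl}magnesium chloride | CC[Si](CC)(CC)OC(C)(C)CCCCCCCCCCc1nc2ccccc2c(OCc2ccccc2)c1[Mg]Cl
F5 | step 6 | 4-(benzyloxy)-2-[11-methyl-11-(triethylsilyloxy)dodecyl]-3-(4,4,5,5-tetramethyl-1,3,2-dioxaborolan-2-yl)quinoline | CC[Si](CC)(CC)OC(C)(C)CCCCCCCCCCc1nc2ccccc2c(OCc2ccccc2)c1B1OC(C)(C)C(C)(C)O1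
F6 | step 7 | 12-[4-(benzyloxy)-3-methoxyquinolin-2-yl]-2-methyldodecan-2-ol | COc1c(CCCCCCCCCCC(C)(C)O)nc2ccccc2c1OCc1ccccc1
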